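## Structural features

The target is a C2-symmetric, fully substituted tetrahydrofuran (ring atoms O1, C2, C3, C4, C5) with 4-hydroxyphenyl groups on C2 and C5 and 2,4-dihydroxybenzoyl groups on C3 and C4. All four ring carbons are contiguous stereocentres, (2S,3R,4R,5S): the two aryl groups are trans, the two aroyl groups are trans, and each aroyl group is cis to the aryl group on the neighbouring carbon. This cis,trans,cis array is not the most stable one. C3 and C4 are α to aryl ketones and O1 is β to both carbonyl groups, so base can invert them by enolisation or by retro-oxa-Michael ring opening, with the all-trans isomer as the end point. C2 and C5 are 4-hydroxybenzylic ether carbons that can ionise under acid, and the six phenols exclude strongly basic or oxidising conditions late in the route. The skeleton is simple, so the real difficulty is stereochemical: the 2,3-cis and 4,5-cis relationships must be set under kinetic control and then carried to the end under nearly neutral conditions. The key step exploits the fact that C2 and C5 are both bonded to O1. An acyclic bis(propargylic) ether already holds O1, C2, C5, both aryl groups and both absolute configurations; C3 and C4 are its inner alkyne carbons, so one C3–C4 bond closes the ring and leaves the two future carbonyl carbons as exocyclic arylmethylidene carbons.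

## Logic of the disconnections

17 ⇒ 16. The six phenolic O–H bonds are replaced by O–Si bonds. Free phenols would quench the organometallic and hydride reagents used earlier and would not survive the oxidation that forms the ketones; silicon is chosen because buffered fluoride removes it. The forward step must stay non-basic, because C3 and C4 of 16 and 17 are epimerisable.

16 ⇒ 15. The two ketone C=O bonds are taken back to secondary carbinols. At that level C3 and C4 cannot enolise, so the stereocentres can be installed and purified without risk, and a benzylic carbinol is exactly what hydroboration–oxidation leaves. The forward oxidation must be neutral and must spare electron-rich arenes.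

15 ⇒ 13 (through 14). The C3–H and C4–H bonds and the two benzylic C–O bonds are cut, the retron of a twofold syn hydroboration with oxidation. This removes four stereocentres at once and leaves a flat, C2-symmetric 1,3-diene whose only stereocentres are C2 and C5. An oxidative 1,4-functionalisation of the diene termini was not chosen, because it leads through a tetrasubstituted C3=C4 alkene that would need an anti addition of hydrogen, for which no dependable chemical reagent exists. The forward step must place boron on the exocyclic carbons, attack the first alkene from the face opposite the neighbouring aryl group, and deliver the second B–H bond within the same molecule so that 3,4-trans results.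

13 ⇒ 11 (through 12). The C3–C4 bond is cut; this is the strategic disconnection. It opens the only ring and leads to 11, which is acyclic, twofold symmetric and has only two stereocentres; the two alkene geometries of 13 follow from the cis addition of the metal. The forward step must couple the inner alkyne carbons only and must not break the propargylic C–O bonds.

11 ⇒ 8 + 10. The two C(sp)–C(aryl) bonds are cut. This makes the route convergent, puts the two most electron-rich rings into 10, and leaves terminal alkynes in 8, which the preceding ether formation needs. The forward coupling must run at room temperature with an amine base, since an electron-rich, ortho-substituted bromide is sluggish and aryl silyl ethers do not tolerate carbonate or hydroxide.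

8 ⇒ 6 + 7. One C–O bond of the ether is cut, which divides the C2-symmetric ether into a nucleophilic and an electrophilic half of the same carbon skeleton. The stereocentre of 6 is kept as it is, whereas that of 7 disappears in a copper allenylidene and is set again by a chiral ligand, so 7 may be racemic. The demand is a copper catalyst that controls the new centre although the nucleophile is a hindered secondary alcohol.

6 ⇒ 5 and 7 ⇒ 5. The ester C–O bond of 7 is cut, and 6 is traced to the same racemate without cutting a skeletal bond, by selecting one enantiomer. Both halves of 8 then come from one simple alcohol. The demand is a lipase that distinguishes the aryl group from the ethynyl group well enough to leave 6 in high enantiomeric purity.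

5 ⇒ 3 + 4. The C–C bond between the carbinol carbon and the alkyne is cut. No stereocontrol is asked of the forward addition, because the resolution follows.

3 ⇒ 1 + 2 and 10 ⇒ 9 + 2. O–Si bonds are cut, back to commercial phenols; the silylations only have to go to completion.

## Other disconnections considered

Alternative 1: The cut is at the two C–aryl bonds on C2 and C5. In the forward sense the trans-diamide A1, which has only C3 and C4 as stereocentres, would be arylated twice with the aryl iodide A2 under Pd(OAc)2 and AgOAc to give A3. Each quinolin-8-yl amide group would guide palladium to the C–H bond on its own face through a five-membered cyclometalated ring.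
- In its favour: the 2,3-cis and 4,5-cis relationships, the hard part of the target, would follow from the geometry of the cyclometalation and not from a steric preference. On this point the alternative is the better plan, because the chosen route relies on face selection and intramolecular delivery in a hydroboration. A1 is also smaller than 11, and 2,5-trans follows from 3,4-trans, so the two plans are equal on that relationship.
- Against it here: the bonds to be arylated are α-oxygen methylene C–H bonds that must react twice on one ring, the second time beside a new aryl group. A3 is still two aryl ketones away from 17, and converting hindered quinolin-8-yl amides into ketones needs activation and an aryl-metal reagent under basic conditions, the conditions under which a cis acyl group beside an aryl group epimerises. The benzyl ethers would finally be hydrogenolysed next to two benzylic ring C–O bonds.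
- Comparison: the step counts should be close. The alternative places its least predictable operations after the stereocentres are set, whereas the chosen plan sets C3 and C4 late and afterwards touches them only with neutral reagents.

Alternative 2: The cut removes, in one step, the aryl group on C2, the whole aroyl group on C3 and the acyl–aryl bond within it. In the forward sense the cis-dihydrofuran A4, which already carries the C4 aroyl and C5 aryl groups, would react with the aryl iodide A2, carbon monoxide A6 and the boronic acid A5 under palladium catalysis. Palladium would add with the aryl group syn across the C2=C3 enol ether bond (aryl to C2), A6 would insert into the C3–Pd bond, and A5 would transfer its aryl group to give A7.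
- In its favour: three bonds and two stereocentres form in one operation, and syn addition fixes 2,3-cis by mechanism. Addition anti to the two cis substituents should give 3,4-trans; on this relationship the substrate bias is clearer than in the second hydroboration of the chosen route, and the alternative is the better. A7 is one deprotection from 17, so the end of the route is also shorter.
- Against it here: the palladium on C3 would sit syn to the hydrogen on C4, which is also α to a ketone, so β-hydride elimination competes with insertion of A6. Direct coupling of A2 with A5, with or without A6, bypasses the alkene. A4 is a β,γ-unsaturated ketone that can slip into conjugation with loss of both stereocentres, and as an enantiopure cis-disubstituted dihydrofuran it is a problem of nearly the same rank as the target. Six benzyl ethers must be hydrogenolysed without cleaving the benzylic ring C–O bonds.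
- Comparison: after its key step the alternative is shorter. Before it, the stereochemical burden is moved into A4, where the chosen plan needs only 11 with two centres. The three-component step has several competing channels, while the ring closure of step 8 has one main competitor.

Alternative 3: The cut is at both acyl–aryl bonds, each taken together with the neighbouring phenolic C–O bond. In the forward sense the dicarboxylate of A8 would add through oxygen to two equivalents of the aryne A9, released by fluoride from the silyl triflate A10. Each aryl carbanion formed would capture the acyl group beside it, giving the ortho-hydroxyaryl ketones of A11.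
- In its favour: the aryl ketone and its free ortho-phenol would form in one event without an aryl-metal reagent. Carboxylate α-carbons are far less acidic than ketone α-carbons, so C3 and C4 would be safer during this step than in the last steps of the chosen route, and on this point the alternative is the better. No stereocentre is created, so only regiochemistry is asked, and on that count the two plans are equal.
- Against it here: the regiochemistry depends on the chlorine atoms, which must later be removed with four benzyl groups by hydrogenolysis beside benzylic ring C–O bonds. Each acyl transfer competes with simple O-arylation, and two must succeed on one molecule. The β-alkoxy ketones, once formed, must survive fluoride and carboxylate. A8 already contains all four stereocentres in the cis,trans,cis array, so the central problem is only moved into its synthesis, and A10 needs its own preparation.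
- Comparison: structurally this is the most conservative plan (ring and stereocentres first). Mechanistically it is less controllable than a tether-enforced cyclometalation, and in step economy it is clearly longer.

Key step: step 8

Remark: TBS = tert-butyldimethylsilyl and TBSO = tert-butyldimethylsilyloxy. The same spatial arrangement at the two ether carbons is S in 6 and 8 (aryl outranks ethynyl), R in 11, 12 and 13 (arylethynyl, then the ring alkene carbon, outrank aryl) and S again at C2 and C5 from 14 on (aryl outranks the sp3 ring carbon). Nothing is inverted along the route. The SMILES of 11 and 13 encode R,R centres and Z,Z alkenes, as the mechanism of step 8 requires, so neither structure needs correction.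

Assumption: the CuOTf complex of one enantiomer of Ph-pybox, 2,6-bis(4-phenyl-4,5-dihydrooxazol-2-yl)pyridine, is taken to give the S configuration at the new ether carbon with 6 as nucleophile. Whichever enantiomer delivers 8 rather than the meso ether is the one used.

## Route

Step 1
Reactants: 1 4-hydroxybenzaldehyde; 2 tert-butyldimethylsilyl chloride
Product: 3 4-(TBSO)benzaldehyde
Conditions: imidazole (2.5 equiv), DMF, 0 °C → rt
Reagents that add atoms: 2 tert-butyldimethylsilyl chloride, CC(C)(C)[Si](C)(C)Cl
Why: Standard silylation of a phenol; the aldehyde is untouched and the silyl ether tolerates every later step that avoids hydroxide, alkoxide or carbonate.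

Step 2
Reactants: 3 4-(TBSO)benzaldehyde; 4 ethynylmagnesium bromide
Product: 5 rac-1-[4-(TBSO)phenyl]prop-2-yn-1-ol
Conditions: THF, 0 °C → rt; sat. aq. NH4Cl
Reagents that add atoms: 4 ethynylmagnesium bromide, C#C[Mg]Br
Why: Grignard addition of an alkynyl nucleophile to an aldehyde; the product is deliberately racemic because step 3 resolves it and step 4 needs the racemate.

Step 3
Reactants: 5 rac-1-[4-(TBSO)phenyl]prop-2-yn-1-ol
Product: 6 (S)-1-[4-(TBSO)phenyl]prop-2-yn-1-ol
Conditions: Novozym 435 (immobilised lipase B of Candida antarctica), vinyl acetate (3 equiv), MTBE, 30 °C, stopped just past half conversion (chiral HPLC); filter; chromatography on silica gel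
Reagents that add atoms: none
Why: Lipase-catalysed kinetic resolution by enantioselective transesterification: the enzyme should acetylate the R enantiomer (aryl as the large, ethynyl as the medium group) and leave 6, whose S centre is carried unchanged to one ether carbon of 8. Running slightly past half conversion trades a little material for the enantiomeric purity of the unreacted alcohol, and the (R)-acetate formed alongside is removed by chromatography.

Step 4
Reactants: 5 rac-1-[4-(TBSO)phenyl]prop-2-yn-1-ol
Product: 7 rac-1-[4-(TBSO)phenyl]prop-2-yn-1-yl acetate
Conditions: Ac2O (1.5 equiv), Et3N (2 equiv), DMAP (5 mol%), CH2Cl2, 0 °C → rt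
Reagents that add atoms: acetic anhydride, CC(=O)OC(C)=O
Why: DMAP-catalysed acylation of a secondary alcohol; the electrophile is made racemic on purpose because step 5 erases its stereocentre, and the (R)-acetate separated in step 3 has the same constitution and can be added to the same batch.

Step 5
Reactants: 6 (S)-1-[4-(TBSO)phenyl]prop-2-yn-1-ol; 7 rac-1-[4-(TBSO)phenyl]prop-2-yn-1-yl acetate
Product: 8 (S,S)-bis{1-[4-(TBSO)phenyl]prop-2-yn-1-yl} ether
Conditions: 7 (1.3 equiv), CuOTf·0.5C6H6 (5 mol%), Ph-pybox (10 mol%, the enantiomer that gives the (S,S) ether), iPr2NEt (1.5 equiv), 4 Å MS, THF, −20 → 0 °C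
Reagents that add atoms: none
Why: Copper-catalysed asymmetric propargylic etherification: monovalent copper and the amine convert 7 into a copper acetylide that loses acetate to give a copper allenylidene, in which the stereocentre of 7 no longer exists. 6 adds through oxygen to the γ-carbon under control of the pybox ligand, which sets the second S centre, while the centre of 6 is not touched. No alcohol solvent is present, so 6 is the only oxygen nucleophile, and both alkynes of 8 remain terminal for step 7.

Step 6
Reactants: 9 4-bromoresorcinol; 2 tert-butyldimethylsilyl chloride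
Product: 10 1-bromo-2,4-bis(TBSO)benzene
Conditions: imidazole (5 equiv), DMF, rt
Reagents that add atoms: 2 tert-butyldimethylsilyl chloride, CC(C)(C)[Si](C)(C)Cl
Why: Twofold silylation of a resorcinol; the hindered hydroxyl ortho to bromine is driven to completion by excess reagent.

Step 7
Reactants: 8 (S,S)-bis{1-[4-(TBSO)phenyl]prop-2-yn-1-yl} ether; 10 1-bromo-2,4-bis(TBSO)benzene
Product: 11 (R,R)-bis{3-[2,4-bis(TBSO)phenyl]-1-[4-(TBSO)phenyl]prop-2-yn-1-yl} ether
Conditions: 10 (2.3 equiv), PdCl2(PhCN)2 (5 mol%), P(t-Bu)3·HBF4 (10 mol%), CuI (5 mol%), iPr2NH (4 equiv), 1,4-dioxane, degassed, rt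
Reagents that add atoms: 10 1-bromo-2,4-bis(TBSO)benzene, CC(C)(C)[Si](C)(C)Oc1ccc(Br)c(O[Si](C)(C)C(C)(C)C)c1
Why: Twofold Sonogashira coupling; the electron-rich, bulky phosphine lets zerovalent palladium insert into the electron-rich, ortho-substituted C–Br bond at room temperature, and the amine base leaves the aryl silyl ethers and the propargylic stereocentres untouched. The descriptors change from S to R only because the alkynyl group now outranks aryl.

Step 8
Reactants: 11 (R,R)-bis{3-[2,4-bis(TBSO)phenyl]-1-[4-(TBSO)phenyl]prop-2-yn-1-yl} ether
Product: 13 (2R,5R,3Z,4Z)-3,4-bis{[2,4-bis(TBSO)phenyl]methylidene}-2,5-bis[4-(TBSO)phenyl]tetrahydrofuran, via zirconacyclopentadiene 12 (not isolated)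
Conditions: Cp2ZrCl2 (1.2 equiv), n-BuLi (2.4 equiv), THF, −78 °C, 1 h; 11 added at −78 °C (0.02 M), then rt, 3 h; AcOH (6 equiv), 0 °C
Reagents that add atoms: none
Why: Cp2ZrBu2 loses butane on warming to give the butene complex of divalent zirconium, which exchanges butene for one alkyne of 11 to form a zirconacyclopropene; insertion of the tethered second alkyne into its Zr–C bond (oxidative cyclometalation to tetravalent zirconium) gives 12 and joins the two inner alkyne carbons as C3–C4. The closest known reaction type is the Cp2Zr-mediated bicyclisation of 1,6-diynes, ether-tethered ones included, to Z,Z-1,2-bis(alkylidene) five-membered rings. The tetrahydrofuran ring is closed by C–C bond formation on the metal, exo with respect to both alkynes (both outer carbons stay outside the new ring), in a metallacycle-forming step and not by nucleophilic or radical attack. No new stereocentre is formed: C2 and C5 are spectators whose R,R configuration (2,5-trans) is fixed in the ether, and none of their bonds is touched. The two alkene geometries follow from the mechanism, since zirconium and the ring carbon are cis on each former alkyne and protonolysis of the two Zr–C(sp2) bonds by AcOH proceeds with retention, which places each aryl group on the outside (Z,Z). The selectivity needed is regiochemical and chemoselective: the three-atom tether allows only the inner–inner coupling, moderate dilution favours ring closure over dimerisation, and cyclometalation must outrun β-alkoxide elimination of the propargylic C–O bond, which is helped by the poor leaving group (a secondary alkoxide) and by adding 11 cold to the preformed reagent. The silyl ethers are inert because no free butyllithium remains once Cp2ZrBu2 has formed.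

Step 9
Reactants: 13 (2R,5R,3Z,4Z)-3,4-bis{[2,4-bis(TBSO)phenyl]methylidene}-2,5-bis[4-(TBSO)phenyl]tetrahydrofuran
Product: 15 (S,S)-[(2S,3S,4S,5S)-2,5-bis[4-(TBSO)phenyl]tetrahydrofuran-3,4-diyl]bis{[2,4-bis(TBSO)phenyl]methanol}, via trans-fused borolane 14 (not isolated)
Conditions: BH3·THF (1.1 equiv), THF (0.01 M), 0 °C → rt; then NaBO3·4H2O (6 equiv), THF/H2O 1:1, rt
Reagents that add atoms: sodium perborate tetrahydrate (NaBO3·4H2O, drawn as the peroxoborate dimer), [Na+].[Na+].O[B-]1(O)OO[B-](O)(O)OO1
Why: Cyclic hydroboration of a 1,3-diene, then oxidation with retention: boron takes the exocyclic (less substituted, benzylic) carbon of the first alkene, which also keeps it away from a position β to O1, and hydrogen goes to C3 from the face opposite the C2 aryl group, so the new CH(B) arm lies on the same face as that aryl group. From there the remaining B–H can reach only that same face of the second alkene, which is also the face opposite the C5 aryl group, so hydrogen is delivered to C4 from the other side of the ring plane and the trans-fused borolane 14 carries the 2,3-cis, 3,4-trans, 4,5-cis array. Perborate converts both C–B bonds into C–OH with retention and is mild enough for aryl silyl ethers.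

Step 10
Reactants: 15 (S,S)-[(2S,3S,4S,5S)-2,5-bis[4-(TBSO)phenyl]tetrahydrofuran-3,4-diyl]bis{[2,4-bis(TBSO)phenyl]methanol}
Product: 16 [(2S,3R,4R,5S)-2,5-bis[4-(TBSO)phenyl]tetrahydrofuran-3,4-diyl]bis{[2,4-bis(TBSO)phenyl]methanone}
Conditions: Dess–Martin periodinane (3 equiv), NaHCO3 (10 equiv), CH2Cl2, 0 °C → rt
Reagents that add atoms: none
Why: Dess–Martin oxidation of two secondary benzylic alcohols under bicarbonate buffer; no enolisable intermediate meets base, so C3 and C4 should keep their configuration, and the loss of the two carbinol centres is intended.

Step 11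
Reactants: 16 [(2S,3R,4R,5S)-2,5-bis[4-(TBSO)phenyl]tetrahydrofuran-3,4-diyl]bis{[2,4-bis(TBSO)phenyl]methanone}
Product: 17 [(2S,3R,4R,5S)-2,5-bis(4-hydroxyphenyl)tetrahydrofuran-3,4-diyl]bis[(2,4-dihydroxyphenyl)methanone]
Conditions: TBAF (7 equiv), AcOH (8 equiv), THF, 0 °C → rt; pH 6 phosphate buffer work-up
Reagents that add atoms: none
Why: Fluoride-mediated cleavage of aryl silyl ethers; acetic acid protonates each phenoxide as it forms, so neither enolisation at C3/C4 nor retro-oxa-Michael opening at O1 should set in, and the medium is too mild to ionise the benzylic C2–O and C5–O bonds.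

## Compound list

1 | 4-hydroxybenzaldehyde | O=Cc1ccc(O)cc1 | starting material
2 | tert-butyldimethylsilyl chloride | CC(C)(C)[Si](C)(C)Cl | starting material
3 | 4-(tert-butyldimethylsilyloxy)benzaldehyde | O=Cc1ccc(O[Si](C)(C)C(C)(C)C)cc1 | intermediate
4 | ethynylmagnesium bromide | C#C[Mg]Br | starting material
5 | rac-1-[4-(TBSO)phenyl]prop-2-yn-1-ol | C#CC(O)c1ccc(O[Si](C)(C)C(C)(C)C)cc1 | intermediate
6 | (S)-1-[4-(TBSO)phenyl]prop-2-yn-1-ol | C#C[C@H](O)c1ccc(O[Si](C)(C)C(C)(C)C)cc1 | intermediate
7 | rac-1-[4-(TBSO)phenyl]prop-2-yn-1-yl acetate | C#CC(OC(C)=O)c1ccc(O[Si](C)(C)C(C)(C)C)cc1 | intermediate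
8 | (S,S)-bis{1-[4-(TBSO)phenyl]prop-2-yn-1-yl} ether | C#C[C@@H](c1ccc(O[Si](C)(C)C(C)(C)C)cc1)O[C@@H](C#C)c1ccc(O[Si](C)(C)C(C)(C)C)cc1 | intermediate
9 | 4-bromoresorcinol (4-bromobenzene-1,3-diol) | Oc1ccc(Br)c(O)c1 | starting material
10 | 1-bromo-2,4-bis(TBSO)benzene | CC(C)(C)[Si](C)(C)Oc1ccc(Br)c(O[Si](C)(C)C(C)(C)C)c1 | intermediate
11 | (R,R)-bis{3-[2,4-bis(TBSO)phenyl]-1-[4-(TBSO)phenyl]prop-2-yn-1-yl} ether | CC(C)(C)[Si](C)(C)Oc1ccc(C#C[C@@H](c2ccc(O[Si](C)(C)C(C)(C)C)cc2)O[C@@H](C#Cc2ccc(O[Si](C)(C)C(C)(C)C)cc2O[Si](C)(C)C(C)(C)C)c2ccc(O[Si](C)(C)C(C)(C)C)cc2)c(O[Si](C)(C)C(C)(C)C)c1 | intermediate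
12 | zirconacyclopentadiene: Cp2Zr bonded to the two carbons bearing the 2,4-bis(TBSO)phenyl groups, fused at C3–C4 to the (2R,5R)-2,5-bis[4-(TBSO)phenyl]-2,5-dihydrofuran ring (Cp drawn η1) | CC(C)(C)[Si](C)(C)Oc1ccc(C2=C3[C@@H](c4ccc(O[Si](C)(C)C(C)(C)C)cc4)O[C@H](c4ccc(O[Si](C)(C)C(C)(C)C)cc4)C3=C(c3ccc(O[Si](C)(C)C(C)(C)C)cc3O[Si](C)(C)C(C)(C)C)[Zr]2(C2C=CC=C2)C2C=CC=C2)c(O[Si](C)(C)C(C)(C)C)c1 | intermediate (not isolated)
13 | (2R,5R,3Z,4Z)-3,4-bis{[2,4-bis(TBSO)phenyl]methylidene}-2,5-bis[4-(TBSO)phenyl]tetrahydrofuran (2,5-trans) | CC(C)(C)[Si](C)(C)Oc1ccc(/C=C2\[C@@H](c3ccc(O[Si](C)(C)C(C)(C)C)cc3)O[C@H](c3ccc(O[Si](C)(C)C(C)(C)C)cc3)/C2=C\c2ccc(O[Si](C)(C)C(C)(C)C)cc2O[Si](C)(C)C(C)(C)C)c(O[Si](C)(C)C(C)(C)C)c1 | intermediate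
14 | trans-fused B–H borolane: boron bridges the two benzylic CH[2,4-bis(TBSO)phenyl] carbons on C3 and C4 of the (2S,5S)-2,5-bis[4-(TBSO)phenyl]tetrahydrofuran; H on C3 anti to the C2 aryl group, H on C4 anti to the C5 aryl group (drawn as the monomer) | [BH]1[C@H](c2ccc(O[Si](C)(C)C(C)(C)C)cc2O[Si](C)(C)C(C)(C)C)[C@@H]2[C@@H]([C@H]1c1ccc(O[Si](C)(C)C(C)(C)C)cc1O[Si](C)(C)C(C)(C)C)[C@@H](c1ccc(O[Si](C)(C)C(C)(C)C)cc1)O[C@@H]2c1ccc(O[Si](C)(C)C(C)(C)C)cc1 | intermediate (not isolated)
15 | (S,S)-[(2S,3S,4S,5S)-2,5-bis[4-(TBSO)phenyl]tetrahydrofuran-3,4-diyl]bis{[2,4-bis(TBSO)phenyl]methanol} | O[C@H](c1ccc(O[Si](C)(C)C(C)(C)C)cc1O[Si](C)(C)C(C)(C)C)[C@@H]1[C@@H]([C@H](O)c2ccc(O[Si](C)(C)C(C)(C)C)cc2O[Si](C)(C)C(C)(C)C)[C@@H](c2ccc(O[Si](C)(C)C(C)(C)C)cc2)O[C@@H]1c1ccc(O[Si](C)(C)C(C)(C)C)cc1 | intermediate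
16 | [(2S,3R,4R,5S)-2,5-bis[4-(TBSO)phenyl]tetrahydrofuran-3,4-diyl]bis{[2,4-bis(TBSO)phenyl]methanone} | O=C(c1ccc(O[Si](C)(C)C(C)(C)C)cc1O[Si](C)(C)C(C)(C)C)[C@@H]1[C@@H](C(=O)c2ccc(O[Si](C)(C)C(C)(C)C)cc2O[Si](C)(C)C(C)(C)C)[C@@H](c2ccc(O[Si](C)(C)C(C)(C)C)cc2)O[C@@H]1c1ccc(O[Si](C)(C)C(C)(C)C)cc1 | intermediate
17 | [(2S,3R,4R,5S)-2,5-bis(4-hydroxyphenyl)tetrahydrofuran-3,4-diyl]bis[(2,4-dihydroxyphenyl)methanone] | O=C(c1ccc(O)cc1O)[C@@H]1[C@@H](C(=O)c2ccc(O)cc2O)[C@@H](c2ccc(O)cc2)O[C@@H]1c1ccc(O)cc1 | target

## Step count and least certain steps

Total step count: 11. Longest linear sequence: 9 (steps 1, 2, 3, 5, 7, 8, 9, 10, 11); steps 4 and 6 are one-step branches.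

Step 8 (key step). The most likely failure is loss of the ether. In the zirconacyclopropene formed from the first alkyne the propargylic C–O bond is β to zirconium, and β-alkoxide elimination to an allenylzirconium alkoxide can compete with insertion of the second alkyne, the more so because the carbon is benzylic and carries an electron-rich aryl group. Incomplete protonolysis of the hindered Zr–C bonds is a lesser concern. Fallback: the ring closure is changed from a stoichiometric early-metal cyclometalation to a catalytic, hydrogen-mediated reductive cyclisation. 11 is treated with [Rh(cod)2]OTf and rac-BINAP under 1 atm of H2 in ClCH2CH2Cl at room temperature. Monovalent rhodium should couple the two alkynes oxidatively to a rhodacyclopentadiene, which hydrogen cleaves to the same Z,Z-diene, and a late metal has no oxophilicity to drive alkoxide elimination. The fallback sets out from 11 and returns to the route at 13; it makes no new compound (F0).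

Step 5. The most likely failure is slow capture of the copper allenylidene by a hindered secondary alcohol, so that return of acetate, oligomerisation of the allenylidene or incomplete ligand control (formation of the meso ether) takes over. Fallback: catalyst control is given up for a separation of diastereomers. A portion of 5 is converted with Cl3CCN and catalytic DBU into the racemic propargylic trichloroacetimidate F1. 6 and F1 are then joined with catalytic TMSOTf in CH2Cl2 at −78 °C through the silyloxyphenyl-stabilised propargylic cation (SN1). Only the nucleophile's centre is defined, so 8 should form together with the meso ether F2 and is separated from it by chromatography; the enantiomeric purity of 8 is then that of 6. The fallback sets out from 6 (with F1 made from 5) and returns at 8.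

Step 9. The most likely failure is loss of face control at the second alkene. If the second B–H addition becomes intermolecular, or if the strain of the trans-fused borolane slows the intramolecular path, boron can approach from either face and the 3,4-cis diastereomer results. Partial loss of aryl silyl ethers during the oxidation is a minor risk. Fallback: the hydrogens on C3 and C4 are introduced by reduction instead of hydroboration. 13 is photo-oxygenated (O2, tetraphenylporphyrin, visible light, CH2Cl2, −78 °C); the s-cis diene should take up singlet oxygen in a [4+2] cycloaddition to give the bicyclic endoperoxide F3. Thiourea in MeOH then reduces the O–O bond to the cis-ene-1,4-diol F4, and Dess–Martin periodinane with NaHCO3 oxidises both carbinols to the tetrasubstituted enedione F5. Zinc dust in AcOH at 0 °C finally reduces F5 through its bis-enol to 16. The two ring carbons are protonated under kinetic, acidic conditions; the face taken at the second carbon is not secured, so a diastereomer separation may be needed. The fallback sets out from 13 and returns at 16.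

Step 11. The most likely failure is epimerisation at C3 or C4, or ring opening by retro-oxa-Michael reaction, if phenoxide overruns the buffer while six silyl groups leave. The ortho-silyloxy ketone groups cleave slowest and prolong the exposure. Fallback: the silyl groups are removed before the ketones exist. 15 is desilylated with the same buffered fluoride to the octahydroxy compound F6, which has no enolisable centre. The two benzylic carbinols of F6 are then oxidised with activated MnO2 in acetone at room temperature, a reagent that attacks benzylic alcohols and should spare phenols and benzylic ethers, to give 17 directly. The fallback sets out from 15 and returns at 17.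

Step 3. The most likely failure is insufficient discrimination between the aryl and the ethynyl group by the lipase, so that 6 reaches high enantiomeric purity only at high conversion and with loss of material. Fallback: the centre is set by a catalyst-controlled addition instead of a resolution. 3 is treated with trimethylsilylacetylene and Me2Zn in toluene at 0 °C in the presence of a ProPhenol ligand (the enantiomer that leads to the spatial arrangement of 6), an enantioselective alkynylzinc addition to an aromatic aldehyde, to give the C-silylated propargylic alcohol F7. The alkynyl silyl group is then removed with catalytic AgNO3 in aqueous acetone, which should leave the aryl silyl ether in place. The fallback sets out from 3 and returns at 6; 7 is still made from 5 by step 4.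

## Further compounds

F0 | step 8 | none | none
F1 | step 5 | rac-1-[4-(TBSO)phenyl]prop-2-yn-1-yl 2,2,2-trichloroacetimidate | C#CC(OC(=N)C(Cl)(Cl)Cl)c1ccc(O[Si](C)(C)C(C)(C)C)cc1
F2 | step 5 | meso-(R,S)-bis{1-[4-(TBSO)phenyl]prop-2-yn-1-yl} ether | C#C[C@@H](c1ccc(O[Si](C)(C)C(C)(C)C)cc1)O[C@H](C#C)c1ccc(O[Si](C)(C)C(C)(C)C)cc1
F3 | step 9 | (1R,4S,5R,7R)-1,4-bis[2,4-bis(TBSO)phenyl]-5,7-bis[4-(TBSO)phenyl]-1,4,5,7-tetrahydrofuro[3,4-d][1,2]dioxine (endoperoxide, the two new C–O bonds cis) | CC(C)(C)[Si](C)(C)Oc1ccc([C@@H]2OO[C@H](c3ccc(O[Si](C)(C)C(C)(C)C)cc3O[Si](C)(C)C(C)(C)C)C3=C2[C@@H](c2ccc(O[Si](C)(C)C(C)(C)C)cc2)O[C@@H]3c2ccc(O[Si](C)(C)C(C)(C)C)cc2)c(O[Si](C)(C)C(C)(C)C)c1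
F4 | step 9 | [(2R,5R)-2,5-bis[4-(TBSO)phenyl]-2,5-dihydrofuran-3,4-diyl]bis{[2,4-bis(TBSO)phenyl]methanol}, carbinol on C3 R and on C4 S | O[C@H](c1ccc(O[Si](C)(C)C(C)(C)C)cc1O[Si](C)(C)C(C)(C)C)C1=C([C@@H](O)c2ccc(O[Si](C)(C)C(C)(C)C)cc2O[Si](C)(C)C(C)(C)C)[C@@H](c2ccc(O[Si](C)(C)C(C)(C)C)cc2)O[C@@H]1c1ccc(O[Si](C)(C)C(C)(C)C)cc1
F5 | step 9 | [(2R,5R)-2,5-bis[4-(TBSO)phenyl]-2,5-dihydrofuran-3,4-diyl]bis{[2,4-bis(TBSO)phenyl]methanone} | O=C(c1ccc(O[Si](C)(C)C(C)(C)C)cc1O[Si](C)(C)C(C)(C)C)C1=C(C(=O)c2ccc(O[Si](C)(C)C(C)(C)C)cc2O[Si](C)(C)C(C)(C)C)[C@@H](c2ccc(O[Si](C)(C)C(C)(C)C)cc2)O[C@@H]1c1ccc(O[Si](C)(C)C(C)(C)C)cc1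
F6 | step 11 | (S,S)-[(2S,3S,4S,5S)-2,5-bis(4-hydroxyphenyl)tetrahydrofuran-3,4-diyl]bis[(2,4-dihydroxyphenyl)methanol] | O[C@H](c1ccc(O)cc1O)[C@@H]1[C@@H]([C@H](O)c2ccc(O)cc2O)[C@@H](c2ccc(O)cc2)O[C@@H]1c1ccc(O)cc1
F7 | step 3 | (R)-1-[4-(TBSO)phenyl]-3-(trimethylsilyl)prop-2-yn-1-ol (same spatial arrangement as 6) | C[Si](C)(C)C#C[C@H](O)c1ccc(O[Si](C)(C)C(C)(C)C)cc1
A1 | alternative 1 | (3R,4R)-N,N'-di(quinolin-8-yl)tetrahydrofuran-3,4-dicarboxamide (trans) | O=C(Nc1cccc2cccnc12)[C@@H]1[C@@H](C(=O)Nc2cccc3cccnc23)COC1
A2 | alternative 1 | 1-(benzyloxy)-4-iodobenzene | Ic1ccc(OCc2ccccc2)cc1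
A3 | alternative 1 | cis,trans,cis-2,5-bis(4-benzyloxyphenyl)tetrahydrofuran-3,4-bis(quinolin-8-ylamide) | O=C(Nc1cccc2cccnc12)[C@@H]1[C@@H](C(=O)Nc2cccc3cccnc23)[C@@H](c2ccc(OCc3ccccc3)cc2)O[C@@H]1c1ccc(OCc2ccccc2)cc1
A4 | alternative 2 | (2S,3R)-2-[4-(benzyloxy)phenyl]-3-[2,4-bis(benzyloxy)benzoyl]-2,3-dihydrofuran (cis) | C1=CO[C@H](c2ccc(OCc3ccccc3)cc2)[C@@H]1C(=O)c1ccc(OCc2ccccc2)cc1OCc1ccccc1
A5 | alternative 2 | [2,4-bis(benzyloxy)phenyl]boronic acid | OB(O)c1ccc(OCc2ccccc2)cc1OCc1ccccc1
A6 | alternative 2 | carbon monoxide | [C-]#[O+]
A7 | alternative 2 | hexa-O-benzyl target | O=C(c1ccc(OCc2ccccc2)cc1OCc1ccccc1)[C@@H]1[C@@H](C(=O)c2ccc(OCc3ccccc3)cc2OCc2ccccc2)[C@@H](c2ccc(OCc3ccccc3)cc2)O[C@@H]1c1ccc(OCc2ccccc2)cc1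
A8 | alternative 3 | (2S,3R,4R,5S)-2,5-bis[4-(benzyloxy)phenyl]tetrahydrofuran-3,4-dicarboxylic acid | O=C(O)[C@@H]1[C@@H](C(=O)O)[C@@H](c2ccc(OCc3ccccc3)cc2)O[C@@H]1c1ccc(OCc2ccccc2)cc1
A9 | alternative 3 | 3-chloro-5-(benzyloxy)benzyne | ClC1=CC(OCc2ccccc2)=CC#C1
A10 | alternative 3 | 5-(benzyloxy)-3-chloro-2-(trimethylsilyl)phenyl trifluoromethanesulfonate | C[Si](C)(C)c1c(Cl)cc(OCc2ccccc2)cc1OS(=O)(=O)C(F)(F)F
A11 | alternative 3 | bis(6-chloro) tetra-O-benzyl target | O=C(c1c(O)cc(OCc2ccccc2)cc1Cl)[C@@H]1[C@@H](C(=O)c2c(O)cc(OCc3ccccc3)cc2Cl)[C@@H](c2ccc(OCc3ccccc3)cc2)O[C@@H]1c1ccc(OCc2ccccc2)cc1
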